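Atom labels follow the chromene numbering of the target (O1, C2, C3, C4, C4a, C5–C8, C8a; side chain C1'–C4'). Compound numbers are those of the steps and the compound list below.

## The problem

The target is a 2H-chromene whose benzene ring (ring A) is fully differentiated: O1 at C8a, free hydroxyls at C5 and C8, a cinnamoyl group at C6 and hydrogen only at C7. A synthesis therefore has to place an acyl group between a phenol and a free position of a hydroquinone, and cannot rely on the weak directing differences of a symmetric 1,4-dioxygenated arene. The only stereocentre is C2, a quaternary carbon bound to O1, a methyl group, C3 and C1'. Nothing else in the molecule can control it, so it must be brought in and then only preserved. Once the C3=C4 bond exists, conditions that open the 2H-pyran (heat, light, strong acid) would put C2 at risk, so the chromene double bond should come late. Three groups dictate a mild endgame: the tertiary allylic alcohol at C4' ionizes in acid, the chalcone will not tolerate borane, hydride or organolithium reagents, and the 5,8-hydroquinone is oxidized by air in base. The enabling feature is that C4a and C8a, with O1, form a cyclic enol ether, and that ring A shows 1,4-dioxygenation (C5, C8) with C6 substituted and C7 free. This is the pattern produced when an alkenyl(alkoxy)carbene, a terminal alkyne and carbon monoxide combine in a benzannulation, so ring A can be built in one step on a preformed chiral dihydropyran.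

## Retrosynthesis

**26 to 24 (O8–CH3).** The last operation frees the C8 oxygen from its methyl ether. A hydroquinone monomethyl ether is what the benzannulation delivers, and it can be unmasked by oxidation to quinone 25 and immediate reduction, without the Lewis acids that a tertiary allylic alcohol would not survive. The forward step must be fast and must be followed at once by reduction.

**24 to 23 (C3=C4).** The chromene double bond is removed. The annulation needs an enol ether in which C3 and C4 are saturated, so the double bond is introduced afterwards by dehydrogenation. Hydride loss from C4 is assisted by O1 and the C5 oxygen. Doing this late keeps the sensitive 2H-pyran out of all earlier steps.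

**23 to 22 to 21 (C=O from CH–O; silyl groups).** The ketone is taken back to a carbinol and the two alcohols to silyl ethers. An ynone would be a poor partner for the carbene, and an enone could not be carried through the annulation cleanly, so the acyl carbon travels as a protected propargylic carbinol. The forward steps are one fluoride desilylation and one selective oxidation of an allylic, benzylic alcohol.

**21 to 16 + 19 (C7–C8, C5–C6, C4a–C5; ring A).** All of ring A is disconnected into carbene complex 16, terminal alkyne 19 and one CO ligand. Compared with acylating a preformed dimethoxychromane, this cut fixes the C6 carbon, the free C7 position and the difference between the C5 and C8 oxygens by mechanism. The precursors are a monocyclic dihydropyran complex and a five-carbon alkyne. The forward reaction must insert the alkyne with its substituted carbon next to the CO-derived carbon and must end in the phenol.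

**19 to 18 to 17.** The alkyne is cut at the carbinol carbon into cinnamaldehyde 17 and an ethynyl nucleophile, followed by silylation. It is used as the racemate because this centre becomes the ketone.

**16 to 12 + 13 (C8–C8a, O–CH3).** The carbene carbon is cut from the enol ether carbon. The forward sequence is the standard one: vinylic lithiation of dihydropyran 12, addition to Cr(CO)6 (13) and O-methylation.

**12 to 10 to 5 (enol ether; C1'–C4' side chain).** The enol ether comes from mixed acetal 10 by loss of methanol. The side chain is cut at C4'–CH3 (methyl addition to enone 9), at C2'=C3' (Wittig reaction of aldehyde 8) and at the C2' oxygen (hydroboration of the vinyl group of 5, via 7). The side chain is built here and not after the annulation, because in 5 the vinyl group is the only alkene and no phenol, styrene or enone is present. After ring A exists, borane and methyllithium would face all three. It also makes the carbene non-volatile and the key step more convergent.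

**5 to 4 to 3 to 1 (O1–C8a, C4a=C8a carbon, C6=C7 of linalool).** The acetal is opened to hydroxy enol ether 4, the enol ether carbon is removed (Wittig homologation of lactol 3), and 3 is traced to (R)-linalool 1 by selective ozonolysis. The carbinol carbon of 1 becomes C2 with its C–O bond intact, the vinyl group becomes C1'–C2', C4 and C5 become C3 and C4, and C6 becomes C4a. The hindered O1–C8a bond forms by addition to an oxocarbenium ion, not by arylation of a tertiary alcohol.

## Roads not taken

**Alternative 1:** The cut is at O1–C8a and C4–C4a. An aryne released by fluoride from silyl triflate A3 would be attacked by the tertiary hydroxyl of (S)-mevalonolactone A2, and the aryl anion would then open the lactone to give chromanone A1.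
- Merits: it is convergent and short. Ring A is bought ready-made. The C4 ketone gives C3=C4 by reduction and dehydration, which is easier than the dehydrogenation of step 15. The hydroxyethyl arm is already at the alcohol level, which saves the hydroboration of step 4.
- Weak points: A2 is the antipode of the natural lactone. The nucleophile is a hindered tertiary alcohol on a β-hydroxy lactone that can eliminate or undergo retro-aldol cleavage under basic fluoride. A1 is a β-aryloxy ketone, so reversible ring opening by retro-oxa-Michael reaction threatens C2. The cinnamoyl group must still be put on a 5,8-dimethoxy arene by electrophilic acylation, and two methyl ethers must be removed, the C8 one again through the quinone.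
- Comparison: this road is probably shorter to the bicyclic core and better for C3=C4. The chosen plan answers with a stereocentre that is never β to a carbonyl, a cheap natural-series terpene, and a ring A whose substitution is fixed by mechanism.

**Alternative 2:** The cut is at C3=C4. Ring-closing metathesis of aryl ether A5 with a second-generation Grubbs catalyst would give chromene A4.
- Merits: the double bond that the chosen plan must create by oxidation is formed directly, the side chain can already be complete, and the step count is likely the lowest of all.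
- Weak points: A5 requires an aryl ether of a tertiary allylic alcohol of defined configuration. Nucleophilic aromatic substitution is not available on an electron-rich dimethoxyarene, metal-catalysed C–O coupling of tertiary alcohols is poor, and allylic substitution routes lose the configuration or give the linear ether. The chiral source would be (S)-linalool A6, the other enantiomer, because here the vinyl group becomes C3. A4 still needs C6 acylation in the presence of an acid-sensitive chromene and double demethylation.
- Comparison: this road is better on step count and on C3=C4. The chosen plan never makes the hindered aryl–O bond by arylation (O1–C2 is linalool's own bond, and O1–C8a forms at an oxocarbenium ion), and it delivers ring A with all substituents in place.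

**Alternative 3:** The cut is at C4–C4a and C3–C4. A silyl diazomethane with a boron Lewis acid would add to the ketone of benzofuranone A8, and aryl migration would insert C4 to give chromanone A7.
- Merits: the stereocentre comes from a catalytic enantioselective allylation (a zerovalent palladium catalyst, Pd2(dba)3 with a chiral phosphinooxazoline), so either enantiomer is available. The allyl group gives the complete side chain in one cross-metathesis with A9, which is clearly better than steps 4–7 of the chosen plan. The C3 ketone leads to C3=C4 by reduction and dehydration.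
- Weak points: the carbonyl of A8 is hindered (quaternary C2, peri methoxy) and electron-rich. Aryl migration competes with migration of C2 and with epoxide formation. A7 can be homologated again and enolizes readily toward C4. Ring A again needs acylation and demethylation.
- Comparison: this road is stronger on the side chain and on independence from the chiral pool. The chosen plan has a key step of a known substrate class and the complete ring A.

Key step: step 12

Assumptions on the chemistry:
- Commercial (R)-(−)-linalool of high enantiomeric purity is used. The route transfers its purity and cannot raise it.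
- Alkyne 19 is racemic, so 20, 21 and 22 are pairs of epimers at the carbinol carbon, which converge in step 14.

## Route

Step 1
Reactants: 1 (R)-linalool
Product: 3 (5R)-5-ethenyl-5-methyloxolan-2-ol (both anomers), via ozonide 2 (not isolated)
Conditions: O3, CH2Cl2, −78 °C (Sudan Red 7B end point); then Me2S, −78 °C → rt
Reagents that add atoms: ozone, [O-][O+]=O
Why: Ozone should attack the electron-rich trisubstituted alkene much faster than the monosubstituted vinyl group (chemoselective ozonolysis with a dye end point); reduction of ozonide 2 gives the γ-hydroxy aldehyde, which closes to lactol 3. The carbinol centre is not touched.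

Step 2
Reactants: 3 (5R)-5-ethenyl-5-methyloxolan-2-ol
Product: 4 (3R)-7-methoxy-3-methylhepta-1,6-dien-3-ol (E/Z mixture at the enol ether)
Conditions: MeOCH2PPh3Cl (3 equiv), KN(SiMe3)2 (3 equiv), THF, 0 °C → rt
Reagents that add atoms: (methoxymethyl)triphenylphosphonium chloride, COC[P+](c1ccccc1)(c1ccccc1)c1ccccc1.[Cl-]
Why: Wittig one-carbon homologation of a lactol through its open hydroxy aldehyde form; excess ylide is used because the lactol hydroxyl is deprotonated first. The enol ether geometry is of no consequence.

Step 3
Reactants: 4 (3R)-7-methoxy-3-methylhepta-1,6-dien-3-ol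
Product: 5 (6R)-6-ethenyl-2-methoxy-6-methyloxane (both anomers)
Conditions: PPTS (cat.), CH2Cl2, rt
Reagents that add atoms: none
Why: Protonation of the enol ether gives an oxocarbenium ion that the tertiary hydroxyl traps in a six-membered ring (acid-catalysed intramolecular acetalization); this makes the later O1–C8a bond. PPTS is too weak to ionize the tertiary allylic alcohol.

Step 4
Reactants: 5 (6R)-6-ethenyl-2-methoxy-6-methyloxane
Product: 7 2-[(2R)-6-methoxy-2-methyloxan-2-yl]ethan-1-ol, via B-alkyl-9-BBN adduct 6 (not isolated)
Conditions: 9-BBN, THF, 0 °C → rt; then aq. NaOH, H2O2, 0 °C → rt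
Reagents that add atoms: hydrogen peroxide, OO
Why: Anti-Markovnikov hydroboration of the only alkene with 9-BBN and oxidation of the C–B bond with retention; the mixed acetal is inert to borane and to alkaline peroxide. The arrangement at the quaternary carbon is unchanged (6 reads S only because boron ranks below carbon).

Step 5
Reactants: 7 2-[(2R)-6-methoxy-2-methyloxan-2-yl]ethan-1-ol
Product: 8 2-[(2R)-6-methoxy-2-methyloxan-2-yl]acetaldehyde
Conditions: Dess–Martin periodinane, pyridine, CH2Cl2, 0 °C → rt
Reagents that add atoms: none
Why: Dess–Martin oxidation of a primary alcohol to the aldehyde; pyridine buffers the acetic acid formed so that the acetal survives.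

Step 6
Reactants: 8 2-[(2R)-6-methoxy-2-methyloxan-2-yl]acetaldehyde
Product: 9 (3E)-5-[(2R)-6-methoxy-2-methyloxan-2-yl]pent-3-en-2-one
Conditions: Ph3P=CHC(O)CH3, toluene, 80 °C
Reagents that add atoms: 1-(triphenylphosphoranylidene)propan-2-one, CC(=O)C=P(c1ccccc1)(c1ccccc1)c1ccccc1
Why: Wittig olefination with a ketone-stabilized ylide, which should give the (E)-enone; the neutral conditions do not open the β-alkoxy aldehyde.

Step 7
Reactants: 9 (3E)-5-[(2R)-6-methoxy-2-methyloxan-2-yl]pent-3-en-2-one
Product: 10 (3E)-5-[(2R)-6-methoxy-2-methyloxan-2-yl]-2-methylpent-3-en-2-ol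
Conditions: MeLi, Et2O, −78 °C; then H2O
Reagents that add atoms: methyllithium, [Li]C
Why: 1,2-Addition of methyllithium to the enone carbonyl at low temperature gives the tertiary allylic alcohol C4'; the acetal does not react.

Step 8
Reactants: 10 (3E)-5-[(2R)-6-methoxy-2-methyloxan-2-yl]-2-methylpent-3-en-2-ol
Product: 12 trimethyl{[(3E)-2-methyl-5-[(2R)-2-methyl-3,4-dihydro-2H-pyran-2-yl]pent-3-en-2-yl]oxy}silane, via silyl ether 11 (not isolated)
Conditions: TMSOTf (2.5 equiv), i-Pr2NEt (3 equiv), CH2Cl2, −20 °C → rt
Reagents that add atoms: trimethylsilyl trifluoromethanesulfonate, C[Si](C)(C)OS(=O)(=O)C(F)(F)F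
Why: The silyl triflate first silylates the tertiary alcohol and then ionizes the methyl acetal to the cyclic oxocarbenium ion, which the hindered amine deprotonates to the enol ether (acetal to enol ether elimination with silyl triflate and amine). Loss of methoxide should be preferred over ring opening because the ring oxygen sits on a tertiary carbon.

Step 9
Reactants: 12 trimethyl{[(3E)-2-methyl-5-[(2R)-2-methyl-3,4-dihydro-2H-pyran-2-yl]pent-3-en-2-yl]oxy}silane; 13 chromium hexacarbonyl
Product: 16 pentacarbonyl{methoxy[(2R)-2-methyl-2-[(2E)-4-methyl-4-(trimethylsilyloxy)pent-2-en-1-yl]-3,4-dihydro-2H-pyran-6-yl]methylidene}chromium, via vinyllithium 14 (not isolated), via lithium acylchromate 15 (not isolated)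
Conditions: t-BuLi, THF/pentane, −78 → 0 °C; Cr(CO)6, Et2O, 0 °C → rt; then Me3OBF4, CH2Cl2, 0 °C
Reagents that add atoms: trimethyloxonium tetrafluoroborate, C[O+](C)C.F[B-](F)(F)F
Why: Fischer carbene synthesis: vinylic deprotonation of the cyclic enol ether next to oxygen, addition of the vinyllithium to a CO ligand, and O-methylation of the acylate. The silyl ether and the isolated alkene are inert to t-BuLi at this temperature.

Step 10
Reactants: 17 (E)-cinnamaldehyde
Product: 18 rac-(1E)-1-phenylpent-1-en-4-yn-3-ol
Conditions: HC≡CMgBr, THF, 0 °C; then H2O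
Reagents that add atoms: ethynylmagnesium bromide, C#C[Mg]Br
Why: Grignard 1,2-addition of an acetylide to the enal carbonyl; the racemate is wanted because this carbon becomes the ketone.

Step 11
Reactants: 18 rac-(1E)-1-phenylpent-1-en-4-yn-3-ol
Product: 19 rac-tert-butyldimethyl{[(1E)-1-phenylpent-1-en-4-yn-3-yl]oxy}silane
Conditions: TBSCl, imidazole, DMF, rt
Reagents that add atoms: tert-butyldimethylsilyl chloride, CC(C)(C)[Si](C)(C)Cl
Why: Standard silylation of a secondary alcohol; the bulky silyloxy group also raises the steric bias needed in step 12.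

Step 12
Reactants: 16 pentacarbonyl{methoxy[(2R)-2-methyl-2-[(2E)-4-methyl-4-(trimethylsilyloxy)pent-2-en-1-yl]-3,4-dihydro-2H-pyran-6-yl]methylidene}chromium; 19 rac-tert-butyldimethyl{[(1E)-1-phenylpent-1-en-4-yn-3-yl]oxy}silane
Product: 21 (2R)-6-[(2E)-1-(tert-butyldimethylsilyloxy)-3-phenylprop-2-en-1-yl]-8-methoxy-2-methyl-2-[(2E)-4-methyl-4-(trimethylsilyloxy)pent-2-en-1-yl]chroman-5-ol (two epimers at the silyloxy carbon), via tricarbonylchromium arene complex 20 (not isolated)
Conditions: THF (degassed), 50 °C, argon; then air, rt
Reagents that add atoms: none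
Why: Loss of one CO from the zerovalent chromium carbene 16 opens a site for the alkyne; insertion with the unsubstituted alkyne carbon bonding to the carbene carbon gives a vinylcarbene, CO insertion gives a dienylketene, and 6π-electrocyclization between C4a and the ketene carbon followed by enolization gives the phenol as complex 20, from which air releases 21. The closest known reaction is the Dötz benzannulation of dihydropyranyl and glycal-derived methoxycarbenes of chromium with terminal alkynes to chroman-type 4-methoxyphenols. Ring A is the only ring formed, and it closes by 6π-electrocyclic closure of the metal-bound dienylketene (a formal [3+2+1] assembly from three carbons of the carbene ligand, two of the alkyne and one CO). No stereocentre is created: C2 is a remote quaternary carbon that cannot epimerize, and the carbinol centre enters with racemic 19. The step needs regioselective insertion, which is steric in origin, since the branched silyloxy substituent avoids the carbene carbon and ends at C6 next to the CO-derived C5, leaving C7 unsubstituted. It also needs phenol formation instead of cyclopentannulation or furan formation, which an alkenyl carbene with a donor alkoxy group in an ether solvent at moderate temperature favours; the moderate temperature should also keep the ortho-hydroxybenzylic silyl ether from ionizing.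

Step 13
Reactants: 21 (2R)-6-[(2E)-1-(tert-butyldimethylsilyloxy)-3-phenylprop-2-en-1-yl]-8-methoxy-2-methyl-2-[(2E)-4-methyl-4-(trimethylsilyloxy)pent-2-en-1-yl]chroman-5-ol
Product: 22 (2R)-6-[(2E)-1-hydroxy-3-phenylprop-2-en-1-yl]-2-[(2E)-4-hydroxy-4-methylpent-2-en-1-yl]-8-methoxy-2-methylchroman-5-ol (two epimers at the carbinol carbon)
Conditions: Bu4NF, AcOH, THF, 0 °C → rt
Reagents that add atoms: none
Why: Fluoride cleaves both silyl ethers; buffering with acetic acid keeps the phenoxide concentration low so that the ortho-hydroxybenzylic alcohol is not driven to an ortho-quinone methide.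

Step 14
Reactants: 22 (2R)-6-[(2E)-1-hydroxy-3-phenylprop-2-en-1-yl]-2-[(2E)-4-hydroxy-4-methylpent-2-en-1-yl]-8-methoxy-2-methylchroman-5-ol
Product: 23 (2E)-1-{(2R)-5-hydroxy-2-[(2E)-4-hydroxy-4-methylpent-2-en-1-yl]-8-methoxy-2-methylchroman-6-yl}-3-phenylprop-2-en-1-one
Conditions: MnO2, CH2Cl2, rt
Reagents that add atoms: none
Why: MnO2 oxidizes the allylic and benzylic secondary alcohol selectively; the tertiary alcohol cannot be oxidized, and the new ketone is chelated by the C5 hydroxyl, which lowers the oxidizability of the phenol. Both epimers give the same chalcone.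

Step 15
Reactants: 23 (2E)-1-{(2R)-5-hydroxy-2-[(2E)-4-hydroxy-4-methylpent-2-en-1-yl]-8-methoxy-2-methylchroman-6-yl}-3-phenylprop-2-en-1-one
Product: 24 (2E)-1-{(2S)-5-hydroxy-2-[(2E)-4-hydroxy-4-methylpent-2-en-1-yl]-8-methoxy-2-methyl-2H-chromen-6-yl}-3-phenylprop-2-en-1-one
Conditions: DDQ (1.2 equiv), 1,4-dioxane (dry), 80 °C
Reagents that add atoms: none
Why: Quinone dehydrogenation of a chroman to a 2H-chromene: hydride leaves C4, assisted by O1 and the C5 oxygen (ortho-quinone methide character), and C3 then loses a proton; the same pattern of a chelated ortho-hydroxy acyl chroman is a standard substrate for this reaction. C2 is not involved, and its descriptor changes from R to S only because C3 now outranks C1'.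

Step 16
Reactants: 24 (2E)-1-{(2S)-5-hydroxy-2-[(2E)-4-hydroxy-4-methylpent-2-en-1-yl]-8-methoxy-2-methyl-2H-chromen-6-yl}-3-phenylprop-2-en-1-one
Product: 26 (2E)-1-{(2S)-5,8-dihydroxy-2-[(2E)-4-hydroxy-4-methylpent-2-en-1-yl]-2-methyl-2H-chromen-6-yl}-3-phenylprop-2-en-1-one (CNP0327890.1), via quinone 25 (not isolated)
Conditions: (NH4)2Ce(NO3)6 (2.2 equiv), MeCN/H2O, 0 °C, short contact; then aq. Na2S2O4, EtOAc, rt
Reagents that add atoms: water, O
Why: Oxidative demethylation of a para-methoxyphenol by tetravalent cerium gives the quinone (water supplies the C8 oxygen and methanol leaves), as is standard for 5,8-dioxygenated chromenes; dithionite reduces the acylquinone at once to the hydroquinone, which the C5–OH to carbonyl hydrogen bond stabilizes.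

## Compound list

1 | (R)-linalool, (3R)-3,7-dimethylocta-1,6-dien-3-ol | C=C[C@@](O)(C)CCC=C(C)C | starting material
2 | (3R)-5-(5,5-dimethyl-1,2,4-trioxolan-3-yl)-3-methylpent-1-en-3-ol (secondary ozonide) | C=C[C@@](O)(C)CCC1OOC(C)(C)O1 | intermediate (not isolated)
3 | (5R)-5-ethenyl-5-methyloxolan-2-ol (both anomers) | C=C[C@@]1(C)CCC(O)O1 | intermediate
4 | (3R)-7-methoxy-3-methylhepta-1,6-dien-3-ol (E/Z mixture) | C=C[C@@](O)(C)CCC=COC | intermediate
5 | (6R)-6-ethenyl-2-methoxy-6-methyloxane (both anomers) | C=C[C@@]1(C)CCCC(OC)O1 | intermediate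
6 | 9-{2-[(2S)-6-methoxy-2-methyloxan-2-yl]ethyl}-9-borabicyclo[3.3.1]nonane | C(C[C@@]1(C)CCCC(OC)O1)B1C2CCCC1CCC2 | intermediate (not isolated)
7 | 2-[(2R)-6-methoxy-2-methyloxan-2-yl]ethan-1-ol | OCC[C@@]1(C)CCCC(OC)O1 | intermediate
8 | 2-[(2R)-6-methoxy-2-methyloxan-2-yl]acetaldehyde | O=CC[C@@]1(C)CCCC(OC)O1 | intermediate
9 | (3E)-5-[(2R)-6-methoxy-2-methyloxan-2-yl]pent-3-en-2-one | CC(=O)/C=C/C[C@@]1(C)CCCC(OC)O1 | intermediate
10 | (3E)-5-[(2R)-6-methoxy-2-methyloxan-2-yl]-2-methylpent-3-en-2-ol | CC(C)(O)/C=C/C[C@@]1(C)CCCC(OC)O1 | intermediate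
11 | {[(3E)-5-[(2R)-6-methoxy-2-methyloxan-2-yl]-2-methylpent-3-en-2-yl]oxy}trimethylsilane | CC(C)(O[Si](C)(C)C)/C=C/C[C@@]1(C)CCCC(OC)O1 | intermediate (not isolated)
12 | trimethyl{[(3E)-2-methyl-5-[(2R)-2-methyl-3,4-dihydro-2H-pyran-2-yl]pent-3-en-2-yl]oxy}silane | CC(C)(O[Si](C)(C)C)/C=C/C[C@@]1(C)CCC=CO1 | intermediate
13 | chromium hexacarbonyl, Cr(CO)6 | O=C=[Cr](=C=O)(=C=O)(=C=O)(=C=O)=C=O | starting material
14 | {(2R)-2-methyl-2-[(2E)-4-methyl-4-(trimethylsilyloxy)pent-2-en-1-yl]-3,4-dihydro-2H-pyran-6-yl}lithium | CC(C)(O[Si](C)(C)C)/C=C/C[C@@]1(C)CCC=C([Li])O1 | intermediate (not isolated)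
15 | lithium pentacarbonyl{[(2R)-2-methyl-2-[(2E)-4-methyl-4-(trimethylsilyloxy)pent-2-en-1-yl]-3,4-dihydro-2H-pyran-6-yl]carbonyl}chromate | CC(C)(O[Si](C)(C)C)/C=C/C[C@@]1(C)CCC=C(O1)C(O[Li])=[Cr](=C=O)(=C=O)(=C=O)(=C=O)=C=O | intermediate (not isolated)
16 | pentacarbonyl{methoxy[(2R)-2-methyl-2-[(2E)-4-methyl-4-(trimethylsilyloxy)pent-2-en-1-yl]-3,4-dihydro-2H-pyran-6-yl]methylidene}chromium | CC(C)(O[Si](C)(C)C)/C=C/C[C@@]1(C)CCC=C(O1)C(OC)=[Cr](=C=O)(=C=O)(=C=O)(=C=O)=C=O | intermediate
17 | (E)-cinnamaldehyde | O=C/C=C/c1ccccc1 | starting material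
18 | rac-(1E)-1-phenylpent-1-en-4-yn-3-ol | C#CC(O)/C=C/c1ccccc1 | intermediate
19 | rac-tert-butyldimethyl{[(1E)-1-phenylpent-1-en-4-yn-3-yl]oxy}silane | C#CC(O[Si](C)(C)C(C)(C)C)/C=C/c1ccccc1 | intermediate
20 | tricarbonyl(η6-arene)chromium complex of 21, metal on ring A (written with the metal fragment set apart) | CC(C)(O[Si](C)(C)C)/C=C/C[C@@]1(C)CCc2c(O)c(C(O[Si](C)(C)C(C)(C)C)/C=C/c3ccccc3)cc(OC)c2O1.[Cr].[C-]#[O+].[C-]#[O+].[C-]#[O+] | intermediate (not isolated)
21 | (2R)-6-[(2E)-1-(tert-butyldimethylsilyloxy)-3-phenylprop-2-en-1-yl]-8-methoxy-2-methyl-2-[(2E)-4-methyl-4-(trimethylsilyloxy)pent-2-en-1-yl]chroman-5-ol (two epimers at the silyloxy carbon) | CC(C)(O[Si](C)(C)C)/C=C/C[C@@]1(C)CCc2c(O)c(C(O[Si](C)(C)C(C)(C)C)/C=C/c3ccccc3)cc(OC)c2O1 | intermediate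
22 | (2R)-6-[(2E)-1-hydroxy-3-phenylprop-2-en-1-yl]-2-[(2E)-4-hydroxy-4-methylpent-2-en-1-yl]-8-methoxy-2-methylchroman-5-ol (two epimers at the carbinol carbon) | CC(C)(O)/C=C/C[C@@]1(C)CCc2c(O)c(C(O)/C=C/c3ccccc3)cc(OC)c2O1 | intermediate
23 | (2E)-1-{(2R)-5-hydroxy-2-[(2E)-4-hydroxy-4-methylpent-2-en-1-yl]-8-methoxy-2-methylchroman-6-yl}-3-phenylprop-2-en-1-one | CC(C)(O)/C=C/C[C@@]1(C)CCc2c(O)c(C(=O)/C=C/c3ccccc3)cc(OC)c2O1 | intermediate
24 | (2E)-1-{(2S)-5-hydroxy-2-[(2E)-4-hydroxy-4-methylpent-2-en-1-yl]-8-methoxy-2-methyl-2H-chromen-6-yl}-3-phenylprop-2-en-1-one | CC(C)(O)/C=C/C[C@@]1(C)C=Cc2c(O)c(C(=O)/C=C/c3ccccc3)cc(OC)c2O1 | intermediate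
25 | (2S)-2-[(2E)-4-hydroxy-4-methylpent-2-en-1-yl]-2-methyl-6-[(2E)-3-phenylprop-2-enoyl]-2H-chromene-5,8-dione | CC(C)(O)/C=C/C[C@@]1(C)C=CC2=C(O1)C(=O)C=C(C2=O)C(=O)/C=C/c1ccccc1 | intermediate (not isolated)
26 | (2E)-1-{(2S)-5,8-dihydroxy-2-[(2E)-4-hydroxy-4-methylpent-2-en-1-yl]-2-methyl-2H-chromen-6-yl}-3-phenylprop-2-en-1-one | CC(C)(O)/C=C/C[C@@]1(C)C=Cc2c(O)c(C(=O)/C=C/c3ccccc3)cc(O)c2O1 | target

## Step count and least certain steps

Total: 16 steps. Longest linear sequence: 14 steps (steps 1–9 and 12–16, from (R)-linalool). The alkyne arm adds steps 10 and 11.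

**Step 12 (key step).**
- Risk: the most likely failure is loss of silanol from the ortho-hydroxybenzylic, cinnamylic silyl ether of 20 or 21. This would give an ortho-quinone methide that closes onto the styrene to a flavene-type by-product. Cyclopentannulation could also compete with phenol formation.
- Fallback: this sets out from carbene 16 and uses a less ionizable alkyne. 16 and the silyl ether of racemic but-3-yn-2-ol, rac-tert-butyl(but-3-yn-2-yloxy)dimethylsilane F1, should give under the same benzannulation (2R)-6-[1-(tert-butyldimethylsilyloxy)ethyl]-8-methoxy-2-methyl-2-[(2E)-4-methyl-4-(trimethylsilyloxy)pent-2-en-1-yl]chroman-5-ol F2. Buffered Bu4NF would give the triol (2R)-6-(1-hydroxyethyl)-2-[(2E)-4-hydroxy-4-methylpent-2-en-1-yl]-8-methoxy-2-methylchroman-5-ol F3. MnO2 would give the acetophenone 1-{(2R)-5-hydroxy-2-[(2E)-4-hydroxy-4-methylpent-2-en-1-yl]-8-methoxy-2-methylchroman-6-yl}ethan-1-one F4. Claisen–Schmidt condensation of F4 with benzaldehyde (KOH, EtOH, under argon) would return to the route at 23.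

**Step 8.**
- Risk: the silyl triflate may ionize the wrong bond, either the ring C–O bond of the acetal (ring opening) or the tertiary allylic silyl ether, instead of expelling methoxide.
- Fallback: this sets out from 10 and replaces the cationic elimination by dehydration of a hemiacetal. Dilute aqueous acetic acid would hydrolyse the methyl acetal to the lactol (6R)-6-[(2E)-4-hydroxy-4-methylpent-2-en-1-yl]-6-methyloxan-2-ol F5. MsCl and Et3N (0 °C to rt, one equivalent, the tertiary alcohol being far slower) would dehydrate it through the anomeric sulfonate to (3E)-2-methyl-5-[(2R)-2-methyl-3,4-dihydro-2H-pyran-2-yl]pent-3-en-2-ol F6. TMSCl and imidazole would then give 12.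

**Step 15.**
- Risk: two-electron oxidation may occur at the methoxyphenol instead of hydride abstraction at C4, and the acidic hydroquinone by-product may dehydrate the tertiary allylic alcohol at 80 °C.
- Fallback: this sets out from 23 and lets the substrate's own quinone do the oxidation. (NH4)2Ce(NO3)6 in aqueous acetonitrile would give (2R)-2-[(2E)-4-hydroxy-4-methylpent-2-en-1-yl]-2-methyl-6-[(2E)-3-phenylprop-2-enoyl]chromane-5,8-dione F7. Triethylamine in CH2Cl2 would move a C4 proton to O8 (quinone to ortho-quinone methide tautomerization, as in the base-induced conversion of prenylquinones into chromenols), and a 1,5-hydrogen shift from C3 to O5 would then aromatize ring A. This arrives directly at 26 and replaces steps 15 and 16, but the isomerization of a chroman quinone is less well documented than the DDQ reaction.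

**Step 16.**
- Risk: the electron-rich chromene double bond may be over-oxidized, the tertiary allylic alcohol may ionize in the acidic cerium medium, or the very electrophilic acylquinone may decompose before it is reduced.
- Fallback: this sets out from 23 and moves the oxidation in front of the chromene. The same cerium oxidation of 23 with dithionite work-up (through F7) would give the hydroquinone (2E)-1-{(2R)-5,8-dihydroxy-2-[(2E)-4-hydroxy-4-methylpent-2-en-1-yl]-2-methylchroman-6-yl}-3-phenylprop-2-en-1-one F8. TBSCl and imidazole would silylate the unchelated C8 hydroxyl to (2E)-1-{(2R)-8-(tert-butyldimethylsilyloxy)-5-hydroxy-2-[(2E)-4-hydroxy-4-methylpent-2-en-1-yl]-2-methylchroman-6-yl}-3-phenylprop-2-en-1-one F9. DDQ would dehydrogenate it to (2E)-1-{(2S)-8-(tert-butyldimethylsilyloxy)-5-hydroxy-2-[(2E)-4-hydroxy-4-methylpent-2-en-1-yl]-2-methyl-2H-chromen-6-yl}-3-phenylprop-2-en-1-one F10. Buffered Bu4NF would then give 26, so the last step becomes a mild desilylation.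

## Further compounds

F1 | step 12 | rac-tert-butyl(but-3-yn-2-yloxy)dimethylsilane | C#CC(C)O[Si](C)(C)C(C)(C)C
F2 | step 12 | (2R)-6-[1-(tert-butyldimethylsilyloxy)ethyl]-8-methoxy-2-methyl-2-[(2E)-4-methyl-4-(trimethylsilyloxy)pent-2-en-1-yl]chroman-5-ol (two epimers) | CC(C)(O[Si](C)(C)C)/C=C/C[C@@]1(C)CCc2c(O)c(C(C)O[Si](C)(C)C(C)(C)C)cc(OC)c2O1
F3 | step 12 | (2R)-6-(1-hydroxyethyl)-2-[(2E)-4-hydroxy-4-methylpent-2-en-1-yl]-8-methoxy-2-methylchroman-5-ol (two epimers) | CC(C)(O)/C=C/C[C@@]1(C)CCc2c(O)c(C(C)O)cc(OC)c2O1
F4 | step 12 | 1-{(2R)-5-hydroxy-2-[(2E)-4-hydroxy-4-methylpent-2-en-1-yl]-8-methoxy-2-methylchroman-6-yl}ethan-1-one | CC(C)(O)/C=C/C[C@@]1(C)CCc2c(O)c(C(C)=O)cc(OC)c2O1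
F5 | step 8 | (6R)-6-[(2E)-4-hydroxy-4-methylpent-2-en-1-yl]-6-methyloxan-2-ol (both anomers) | CC(C)(O)/C=C/C[C@@]1(C)CCCC(O)O1
F6 | step 8 | (3E)-2-methyl-5-[(2R)-2-methyl-3,4-dihydro-2H-pyran-2-yl]pent-3-en-2-ol | CC(C)(O)/C=C/C[C@@]1(C)CCC=CO1
F7 | step 15 | (2R)-2-[(2E)-4-hydroxy-4-methylpent-2-en-1-yl]-2-methyl-6-[(2E)-3-phenylprop-2-enoyl]chromane-5,8-dione | CC(C)(O)/C=C/C[C@@]1(C)CCC2=C(O1)C(=O)C=C(C2=O)C(=O)/C=C/c1ccccc1
F8 | step 16 | (2E)-1-{(2R)-5,8-dihydroxy-2-[(2E)-4-hydroxy-4-methylpent-2-en-1-yl]-2-methylchroman-6-yl}-3-phenylprop-2-en-1-one | CC(C)(O)/C=C/C[C@@]1(C)CCc2c(O)c(C(=O)/C=C/c3ccccc3)cc(O)c2O1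
F9 | step 16 | (2E)-1-{(2R)-8-(tert-butyldimethylsilyloxy)-5-hydroxy-2-[(2E)-4-hydroxy-4-methylpent-2-en-1-yl]-2-methylchroman-6-yl}-3-phenylprop-2-en-1-one | CC(C)(O)/C=C/C[C@@]1(C)CCc2c(O)c(C(=O)/C=C/c3ccccc3)cc(O[Si](C)(C)C(C)(C)C)c2O1
F10 | step 16 | (2E)-1-{(2S)-8-(tert-butyldimethylsilyloxy)-5-hydroxy-2-[(2E)-4-hydroxy-4-methylpent-2-en-1-yl]-2-methyl-2H-chromen-6-yl}-3-phenylprop-2-en-1-one | CC(C)(O)/C=C/C[C@@]1(C)C=Cc2c(O)c(C(=O)/C=C/c3ccccc3)cc(O[Si](C)(C)C(C)(C)C)c2O1
A1 | alternative 1 | (2S)-2-(2-hydroxyethyl)-5,8-dimethoxy-2-methylchroman-4-one | OCC[C@@]1(C)CC(=O)c2c(OC)ccc(OC)c2O1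
A2 | alternative 1 | (S)-mevalonolactone, (4S)-4-hydroxy-4-methyloxan-2-one | O=C1C[C@@](C)(O)CCO1
A3 | alternative 1 | 3,6-dimethoxy-2-(trimethylsilyl)phenyl trifluoromethanesulfonate | COc1ccc(OC)c(OS(=O)(=O)C(F)(F)F)c1[Si](C)(C)C
A4 | alternative 2 | (3E)-5-[(2S)-5,8-dimethoxy-2-methyl-2H-chromen-2-yl]-2-methylpent-3-en-2-ol | CC(C)(O)/C=C/C[C@@]1(C)C=Cc2c(OC)ccc(OC)c2O1
A5 | alternative 2 | (3E,6S)-6-(2-ethenyl-3,6-dimethoxyphenoxy)-2,6-dimethylocta-3,7-dien-2-ol | CC(C)(O)/C=C/C[C@@](Oc1c(C=C)c(OC)ccc1OC)(C)C=C
A6 | alternative 2 | (S)-linalool, (3S)-3,7-dimethylocta-1,6-dien-3-ol | C=C[C@](O)(C)CCC=C(C)C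
A7 | alternative 3 | (2S)-5,8-dimethoxy-2-methyl-2-(prop-2-en-1-yl)chroman-3-one | C=CC[C@@]1(C)C(=O)Cc2c(OC)ccc(OC)c2O1
A8 | alternative 3 | (2S)-4,7-dimethoxy-2-methyl-2-(prop-2-en-1-yl)-1-benzofuran-3(2H)-one | C=CC[C@@]1(C)C(=O)c2c(OC)ccc(OC)c2O1
A9 | alternative 3 | 2-methylbut-3-en-2-ol | C=CC(C)(C)O
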